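**Retrosynthetic overview**
- C3=C4 (E-alkylidene lactone): intramolecular Horner–Wadsworth–Emmons reaction of an α-phosphono-γ-lactone with a C3 aldehyde closes the 14-membered ring.
- The C3 aldehyde and the C9/C11 1,3-diketone are released together by retro-aldol opening of the six-membered ring of a carvone-epoxide-derived β-hydroxy aldehyde (6 → 14 ring expansion); C10–C11 is made beforehand by γ-carbanion addition of a β-keto ester to the ring ketone.
- The lactone (C4–C7, O on C6) comes from methyl acetoacetate and an epoxy phosphonoacetate made from (R)-epichlorohydrin.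
- Ring order: epoxide first, on (S)-carvone (fixes C1, C12, C13); then the γ-lactone and the 14-membered carbocycle in one final one-pot operation, in which the cyclohexane ring is opened.

Assumption: C8 (α-carbon of the β-keto ester) is configurationally labile and is taken to settle as the natural 8S epimer; atom labels run C1 (CH–isopropenyl), C2, C3=C4, C5, C6 (O), C7, C8 (CO2Me), C9 (C=O), C10, C11 (C=O), C12/C13 (epoxide), C14.

**Step 1**
Reactants: 1 (S)-(+)-carvone
Product: 2 (1S,4S,6S)-1-methyl-4-(prop-1-en-2-yl)-7-oxabicyclo[4.1.0]heptan-2-one (trans-carvone epoxide)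
Conditions: 30% H2O2, NaOH (cat.), MeOH, 0 °C
Reagents that add atoms: hydrogen peroxide, OO
Why: Weitz–Scheffer nucleophilic epoxidation; hydroperoxide adds to the enone face anti to the isopropenyl group, which sets C12 and C13 relative to C1 (epoxide trans to isopropenyl).

**Step 2**
Reactants: 2 trans-carvone epoxide
Product: 4 3-(triisopropylsilyloxymethylidene) derivative of 2 (ring stereocentres unchanged; drawn E, geometry immaterial), via hydroxymethylene ketone 3 (not isolated)
Conditions: LDA, THF, −78 °C; HCO2CH2CF3; then TIPSOTf, −78 → 0 °C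
Reagents that add atoms: 2,2,2-trifluoroethyl formate, O=COCC(F)(F)F; triisopropylsilyl trifluoromethanesulfonate, CC(C)[Si](OS(=O)(=O)C(F)(F)F)(C(C)C)C(C)C
Why: Claisen formylation of the kinetic enolate at the only enolisable CH2, then O-silylation of the hydroxymethylene enolate; this installs C3 as a fluoride-labile masked aldehyde and leaves the ketone non-enolisable, with no stereocentre touched.

**Step 3**
Reactants: 5 triethyl phosphonoacetate; 6 (R)-epichlorohydrin
Product: 7 ethyl 2-(diethoxyphosphoryl)-3-[(2R)-oxiran-2-yl]propanoate (C2 epimers)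
Conditions: NaH (1.0 equiv), THF–DMF, 0 °C → rt, excess 6
Reagents that add atoms: none
Why: C-alkylation of the phosphonoacetate anion by opening of the epoxide at its CH2 terminus, then closure of the alkoxide onto CH2Cl (epoxide relay, as in malonate/epichlorohydrin chemistry); the stereocentre of 6 is not touched and becomes C6.

**Step 4**
Reactants: 8 methyl acetoacetate; 7 epoxy phosphonoacetate; 4 silyloxymethylidene ketone
Product: 13 target CNP0108136.1, via phosphono lactone 9 (not isolated), via tertiary alcohol 10 (not isolated), via hydroxy aldehyde 11 (not isolated), via seco aldehyde 12 (not isolated)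
Conditions: 8, NaH, THF–DMPU, then 7, 55 °C; LDA (3.2 equiv), −78 → 0 °C; 4, −78 °C; AcOH; TBAF, LiCl, DBU, MeCN–THF (2 mM), −20 °C → rt
Reagents that add atoms: none
Why: Proposed new method: (i) Traube-type C-alkylation of the enolate of 8 at the terminal epoxide carbon of 7, then 5-exo lactonisation of the C6 alkoxide onto the non-enolised phosphonoacetate ester, gives 9 with C6 retained; (ii) the trianion of 9 adds through its γ-carbon 1,2 to the non-enolisable vinylogous silyl ester 4 (Huckin–Weiler dianion aldol on a Stork–Danheiser-type acceptor) to give 10; (iii) fluoride unmasks hydroxy aldehyde 11, whose retro-aldol cleavage of the ring C11–C2 bond is driven by 1,3-diketonate formation and gives aldehyde 12; (iv) Masamune–Roush HWE closure of the α-phosphono lactone onto the aldehyde gives the E-alkylidene lactone and the 14-membered ring, and C8 equilibrates to the more stable epimer; closest known reactions are the Traube lactone synthesis, Weiler dianion additions, retro-aldol ring expansions and HWE macrocyclisations of α-phosphono-γ-butyrolactones.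

**Compound list**
1 | (S)-(+)-carvone | C=C(C)[C@@H]1CC(=O)C(C)=CC1 | starting material
2 | (1S,4S,6S)-1-methyl-4-(prop-1-en-2-yl)-7-oxabicyclo[4.1.0]heptan-2-one | C=C(C)[C@@H]1CC(=O)[C@@]2(C)O[C@H]2C1 | intermediate
3 | 3-(hydroxymethylidene) derivative of 2 (Z enol, lithium salt in the flask) | C=C(C)[C@@H]1/C(=C/O)C(=O)[C@@]2(C)O[C@H]2C1 | intermediate (not isolated)
4 | 3-(triisopropylsilyloxymethylidene) derivative of 2 | C=C(C)[C@@H]1/C(=C\O[Si](C(C)C)(C(C)C)C(C)C)C(=O)[C@@]2(C)O[C@H]2C1 | intermediate
5 | triethyl phosphonoacetate | CCOC(=O)CP(=O)(OCC)OCC | starting material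
6 | (R)-epichlorohydrin | ClC[C@H]1CO1 | starting material
7 | ethyl 2-(diethoxyphosphoryl)-3-[(2R)-oxiran-2-yl]propanoate | CCOC(=O)C(P(=O)(OCC)OCC)C[C@@H]1CO1 | intermediate
8 | methyl acetoacetate | CC(=O)CC(=O)OC | starting material
9 | methyl 2-acetyl-3-[(2S)-4-(diethoxyphosphoryl)-5-oxooxolan-2-yl]propanoate (epimers at C2 and at C–P) | CC(=O)C(C(=O)OC)C[C@H]1CC(P(=O)(OCC)OCC)C(=O)O1 | intermediate (not isolated)
10 | 1,2-adduct of the γ-carbanion of 9 with 4: tertiary alcohol at the former ketone carbon, side chain drawn anti to the epoxide oxygen (this centre is lost later) | C=C(C)[C@@H]1/C(=C\O[Si](C(C)C)(C(C)C)C(C)C)[C@](O)(CC(=O)C(C(=O)OC)C[C@H]3CC(P(=O)(OCC)OCC)C(=O)O3)[C@@]2(C)O[C@H]2C1 | intermediate (not isolated)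
11 | desilylated β-hydroxy aldehyde from 10 | C=C(C)[C@@H]1C(C=O)[C@](O)(CC(=O)C(C(=O)OC)C[C@H]3CC(P(=O)(OCC)OCC)C(=O)O3)[C@@]2(C)O[C@H]2C1 | intermediate (not isolated)
12 | seco aldehyde: C3 aldehyde, C12/C13 epoxy ketone, C9/C11 diketone, C8 methyl ester, α-phosphono lactone | C=C(C)[C@H](CC=O)C[C@@H]1O[C@]1(C)C(=O)CC(=O)C(C(=O)OC)C[C@H]2CC(P(=O)(OCC)OCC)C(=O)O2 | intermediate (not isolated)
13 | CNP0108136.1 (1R,6S,8S,12S,13S in the labels above; C3=C4 E) | C=C(C)[C@@H]1C/C=C2\C[C@H](C[C@H](C(=O)OC)C(=O)CC(=O)[C@@]3(C)O[C@H]3C1)OC2=O | target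

**Step count**
Total steps: 4. Longest linear sequence: 3 (steps 1, 2, 4 from (S)-carvone).

**Steps most likely to fail, with fallbacks**

Step 4 is the weakest. The γ-carbanion may add conjugately to the silyloxymethylidene carbon of 4 instead of 1,2 to the hindered ketone, and the one-flask lactone annulation, ring opening and macrocyclisation may not tolerate each other. The fallback leaves the ring expansion and opens the ring oxidatively; it sets out from 2 and returns at 12. α′-Hydroxylation of 2 (LiHMDS, Davis oxaziridine) gives the hydroxy ketone F1. Pb(OAc)4 in MeOH–benzene cleaves the α-ketol to the aldehyde methyl ester F2. Wittig reaction with Ph3P=CHOMe at −78 °C (salt-free, to protect the α-stereocentre) gives the enol ether F3. Claisen condensation of F3 with the trianion of 9 (made from 8 and 7 as in the first stage of step 4, but isolated) gives the enol ether triketo ester F4. Oxalic acid in wet THF hydrolyses F4 to the seco aldehyde 12, which is then closed to 13 by the LiCl/DBU HWE reaction as a separate step.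

Step 2 may fail if the epoxy ketone enolate does not survive LDA or if silylation is not clean. The fallback avoids strong base; it sets out from 2 and returns at 3. Heating 2 with tert-butoxybis(dimethylamino)methane in toluene gives the enaminone F5. Aqueous AcOH/NaOAc hydrolyses F5 to the hydroxymethylene ketone 3, now isolated, which is silylated (TIPSCl, imidazole) to 4.

Step 3 may fail through attack at C–Cl instead of the epoxide (loss of ee) or through further cyclopropanation of 7. The fallback sets out from 5 and returns at 7. NaH and allyl bromide give ethyl 2-(diethoxyphosphoryl)pent-4-enoate F6. mCPBA gives the racemic epoxide F7. Jacobsen hydrolytic kinetic resolution ((salen)Co(III)OAc, 0.55 equiv H2O, catalyst enantiomer chosen to hydrolyse the 2S-oxirane) leaves 7.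

**Further compounds**
F1 | step 4 | 3-hydroxy derivative of 2 (α′-hydroxy ketone, either epimer) | C=C(C)[C@@H]1C(O)C(=O)[C@@]2(C)O[C@H]2C1
F2 | step 4 | methyl epoxy ester with C2 aldehyde (ring-cleaved 2) | C=C(C)[C@H](C=O)C[C@@H]1O[C@]1(C)C(=O)OC
F3 | step 4 | methyl enol ether of the homologated aldehyde (E/Z) | C=C(C)[C@H](C=COC)C[C@@H]1O[C@]1(C)C(=O)OC
F4 | step 4 | enol ether of seco aldehyde 12 | C=C(C)[C@H](C=COC)C[C@@H]1O[C@]1(C)C(=O)CC(=O)C(C(=O)OC)C[C@H]2CC(P(=O)(OCC)OCC)C(=O)O2
F5 | step 2 | 3-(dimethylaminomethylidene) derivative of 2 | C=C(C)[C@@H]1/C(=C\N(C)C)C(=O)[C@@]2(C)O[C@H]2C1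
F6 | step 3 | ethyl 2-(diethoxyphosphoryl)pent-4-enoate | C=CCC(C(=O)OCC)P(=O)(OCC)OCC
F7 | step 3 | racemic ethyl 2-(diethoxyphosphoryl)-3-(oxiran-2-yl)propanoate | CCOC(=O)C(P(=O)(OCC)OCC)CC1CO1
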